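**Retrosynthetic overview**

- The target is the diacetate of a (2Z)-2-alkylbut-2-ene-1,4-diol with a (3E) side-chain alkene and an (S) ring carbon. The diol comes from hydride reduction of a 2-alkylmaleate, made by carbonylation of the (Z)-enol triflate of a β-keto ester.
- That β-keto ester comes from γ-alkylation of the methyl acetoacetate dianion with an (E)-allylic bromide. The (E)-trisubstituted alkene comes from a (Z)-enol phosphate and Me2CuLi.
- Key C–C bond: crossed Claisen condensation of the ring-bearing C12 acid (as its acyl imidazolide) with the lithium enolate of ethyl acetate.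
- The (S) centre is set by a suprafacial Eschenmoser–Claisen rearrangement of (R)-2,4,4-trimethylcyclohex-2-en-1-ol, itself from a CBS reduction.
- The cyclohexene is the only ring and is formed first, by Michael addition/aldol condensation of isobutyraldehyde with ethyl vinyl ketone.

**Route**

Step 1
Reactants: 1 isobutyraldehyde; 2 ethyl vinyl ketone (pent-1-en-3-one)
Product: 5 2,4,4-trimethylcyclohex-2-en-1-one, via 2,2-dimethyl-5-oxoheptanal 3 (not isolated), via 3-hydroxy-2,4,4-trimethylcyclohexan-1-one 4 (not isolated)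
Conditions: conc. H2SO4 (1 mol %), toluene, 45 °C then reflux, Dean–Stark
Reagents that add atoms: none
Why: Acid-catalysed Robinson-type annulation, in which the enol of 1 adds to enone 2 (intermolecular Michael reaction) and the 1,5-keto aldehyde can only close by aldol condensation through the ethyl CH2, giving the achiral cyclohexenone.

Step 2
Reactants: 5 2,4,4-trimethylcyclohex-2-en-1-one
Product: 6 (1R)-2,4,4-trimethylcyclohex-2-en-1-ol
Conditions: (S)-2-methyl-CBS-oxazaborolidine (10 mol %), BH3·SMe2 (0.7 equiv), THF, −20 °C; MeOH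
Reagents that add atoms: none
Why: Corey–Bakshi–Shibata 1,2-reduction in which the methyl-bearing alkene arm acts as the large group and the ring CH2 as the small one, so the (S)-catalyst delivers hydride to the face that gives the (R)-carbinol (same sense as acetophenone to (R)-1-phenylethanol).

Step 3
Reactants: 6 (1R)-2,4,4-trimethylcyclohex-2-en-1-ol; 7 N,N-dimethylacetamide dimethyl acetal
Product: 10 N,N-dimethyl-2-[(1S)-2,6,6-trimethylcyclohex-2-en-1-yl]acetamide, via mixed N,O-acetal 8 (not isolated), via ketene N,O-acetal 9 (not isolated)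
Conditions: 7 (4 equiv), xylene, 140 °C, 16 h, MeOH distilled off
Reagents that add atoms: none
Why: Eschenmoser–Claisen rearrangement, whose suprafacial [3,3] shift forms the new C–C bond on the ring face that the C–O bond leaves, so (1R) in 6 becomes (1S) in 10 and the alkene moves into the 2,6,6-trimethylcyclohex-2-enyl position.

Step 4
Reactants: 10 N,N-dimethyl-2-[(1S)-2,6,6-trimethylcyclohex-2-en-1-yl]acetamide
Product: 11 2-[(1S)-2,6,6-trimethylcyclohex-2-en-1-yl]ethan-1-ol
Conditions: LiEt3BH (3 equiv), THF, 0 °C → rt; H2O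
Reagents that add atoms: none
Why: Triethylborohydride reduction of a tertiary amide proceeds with C–N cleavage to the primary alcohol, and the stereocentre (β to the carbonyl, not acidic) is untouched.

Step 5
Reactants: 11 2-[(1S)-2,6,6-trimethylcyclohex-2-en-1-yl]ethan-1-ol
Product: 12 (6S)-6-(2-bromoethyl)-1,5,5-trimethylcyclohex-1-ene
Conditions: CBr4, PPh3, CH2Cl2, 0 °C
Reagents that add atoms: carbon tetrabromide, BrC(Br)(Br)Br
Why: Appel reaction (SN2 on the alkoxyphosphonium salt) at an unhindered primary carbon under neutral conditions that leave the ring alkene alone.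

Step 6
Reactants: 12 (6S)-6-(2-bromoethyl)-1,5,5-trimethylcyclohex-1-ene
Product: 14 3-[(1S)-2,6,6-trimethylcyclohex-2-en-1-yl]propanoic acid, via Grignard reagent 13 (not isolated)
Conditions: Mg turnings, THF, 40 °C; CO2 (dry ice), −78 °C → rt; cold 1 M HCl
Reagents that add atoms: carbon dioxide, O=C=O; magnesium, [Mg] (held in 13 only)
Why: Grignard formation from a primary bromide followed by carboxylation adds the one carbon that becomes the methyl-bearing alkene carbon, and the brief cold acid work-up does not move the ring alkene.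

Step 7
Reactants: 14 3-[(1S)-2,6,6-trimethylcyclohex-2-en-1-yl]propanoic acid; 15 ethyl acetate
Product: 18 ethyl 3-oxo-5-[(1S)-2,6,6-trimethylcyclohex-2-en-1-yl]pentanoate, via acyl imidazolide 16 (not isolated), via lithium enolate of ethyl acetate 17 (not isolated)
Conditions: 14, CDI (1.1 equiv), THF, rt, 1 h; added to 17 [15 (3.2 equiv), LiN(SiMe3)2 (3 equiv), THF, −78 °C]; −78 °C, 1 h; sat. NH4Cl
Reagents that add atoms: 1,1'-carbonyldiimidazole, O=C(n1ccnc1)n1ccnc1 (imidazolyl group of 16 only); LiN(SiMe3)2, [Li]N([Si](C)(C)C)[Si](C)(C)C (lithium of 17 only)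
Why: Crossed Claisen condensation in which the ester enolate acylates on the activated imidazolide, and the β-keto ester is deprotonated at once by excess enolate, which drives the reaction and prevents a second addition.

Step 8
Reactants: 18 ethyl 3-oxo-5-[(1S)-2,6,6-trimethylcyclohex-2-en-1-yl]pentanoate
Product: 20 ethyl (2Z)-3-[(diethoxyphosphoryl)oxy]-5-[(1S)-2,6,6-trimethylcyclohex-2-en-1-yl]pent-2-enoate, via sodium enolate 19 (not isolated)
Conditions: NaH (1.1 equiv), Et2O, 0 °C; ClP(O)(OEt)2, 0 °C → rt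
Reagents that add atoms: diethyl chlorophosphate, CCOP(=O)(Cl)OCC; NaH, [NaH] (sodium of 19 only)
Why: O-phosphorylation of the sodium-chelated (U-shaped) β-keto ester enolate gives the (Z)-enol phosphate, with the phosphate cis to the ester.

Step 9
Reactants: 20 ethyl (2Z)-3-[(diethoxyphosphoryl)oxy]-5-[(1S)-2,6,6-trimethylcyclohex-2-en-1-yl]pent-2-enoate
Product: 21 ethyl (2E)-3-methyl-5-[(1S)-2,6,6-trimethylcyclohex-2-en-1-yl]pent-2-enoate
Conditions: Me2CuLi (3 equiv, from CuI + 2 MeLi, Et2O, 0 °C), Et2O, −78 → −45 °C; aq. NH4Cl/NH3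
Reagents that add atoms: lithium dimethylcuprate, [Li+].C[Cu-]C (made from methyllithium, [Li]C, and CuI)
Why: Cuprate addition–elimination on the enol phosphate (Sum–Weiler olefin synthesis) replaces the phosphate by methyl with retention, so the (Z)-phosphate gives the (E)-3-methyl enoate stereospecifically.

Step 10
Reactants: 21 ethyl (2E)-3-methyl-5-[(1S)-2,6,6-trimethylcyclohex-2-en-1-yl]pent-2-enoate
Product: 22 (2E)-3-methyl-5-[(1S)-2,6,6-trimethylcyclohex-2-en-1-yl]pent-2-en-1-ol
Conditions: i-Bu2AlH (2.5 equiv), CH2Cl2, −78 → 0 °C; aq. potassium sodium tartrate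
Reagents that add atoms: none
Why: DIBAL-H reduces the enoate 1,2-selectively to the allylic alcohol without touching the alkene geometry.

Step 11
Reactants: 22 (2E)-3-methyl-5-[(1S)-2,6,6-trimethylcyclohex-2-en-1-yl]pent-2-en-1-ol
Product: 23 (6S)-6-[(3E)-5-bromo-3-methylpent-3-en-1-yl]-1,5,5-trimethylcyclohex-1-ene
Conditions: PBr3 (0.4 equiv), pyridine (cat.), Et2O, −10 → 0 °C; used crude
Reagents that add atoms: phosphorus tribromide, BrP(Br)Br
Why: SN2 bromination of the primary allylic alcohol through its phosphite ester at low temperature, as for geranyl bromide, keeps the (E) geometry.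

Step 12
Reactants: 23 (6S)-6-[(3E)-5-bromo-3-methylpent-3-en-1-yl]-1,5,5-trimethylcyclohex-1-ene; 24 methyl acetoacetate
Product: 26 methyl (6E)-7-methyl-3-oxo-9-[(1S)-2,6,6-trimethylcyclohex-2-en-1-yl]non-6-enoate, via acetoacetate dianion 25 (not isolated)
Conditions: 24, NaH (1.1 equiv), THF, 0 °C; n-BuLi (1.05 equiv), 0 °C; 23, 0 °C → rt; dilute HCl
Reagents that add atoms: NaH, [NaH]; n-butyllithium, [Li]CCCC (metal ions of 25 only)
Why: Weiler dianion alkylation, in which the more basic γ-carbon of the acetoacetate dianion displaces the primary allylic bromide by SN2 without allylic transposition.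

Step 13
Reactants: 26 methyl (6E)-7-methyl-3-oxo-9-[(1S)-2,6,6-trimethylcyclohex-2-en-1-yl]non-6-enoate
Product: 28 methyl (2Z,6E)-7-methyl-3-{[(trifluoromethyl)sulfonyl]oxy}-9-[(1S)-2,6,6-trimethylcyclohex-2-en-1-yl]nona-2,6-dienoate, via sodium enolate 27 (not isolated)
Conditions: NaH (1.1 equiv), THF, 0 °C; PhNTf2, 0 °C → rt
Reagents that add atoms: N-phenylbis(trifluoromethanesulfonimide), O=S(=O)(N(c1ccccc1)S(=O)(=O)C(F)(F)F)C(F)(F)F; NaH, [NaH] (sodium of 27 only)
Why: O-triflation of the chelated sodium enolate gives the (Z)-enol triflate (triflate cis to the ester), and the mild triflating agent spares the three alkenes.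

Step 14
Reactants: 28 methyl (2Z,6E)-7-methyl-3-{[(trifluoromethyl)sulfonyl]oxy}-9-[(1S)-2,6,6-trimethylcyclohex-2-en-1-yl]nona-2,6-dienoate
Product: 29 dimethyl (2Z)-2-{(3E)-4-methyl-6-[(1S)-2,6,6-trimethylcyclohex-2-en-1-yl]hex-3-en-1-yl}but-2-enedioate
Conditions: Pd(OAc)2 (5 mol %), PPh3 (10 mol %), CO (1 atm), MeOH, Et3N, DMF, rt → 40 °C
Reagents that add atoms: carbon monoxide, [C-]#[O+]; methanol, CO
Why: Palladium-catalysed methoxycarbonylation, in which zerovalent palladium formed in situ inserts into the C–OTf bond with retention and CO insertion/methanolysis follow, so the (Z)-triflate gives the maleate with the two esters cis.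

Step 15
Reactants: 29 dimethyl (2Z)-2-{(3E)-4-methyl-6-[(1S)-2,6,6-trimethylcyclohex-2-en-1-yl]hex-3-en-1-yl}but-2-enedioate
Product: 30 (2Z)-2-{(3E)-4-methyl-6-[(1S)-2,6,6-trimethylcyclohex-2-en-1-yl]hex-3-en-1-yl}but-2-ene-1,4-diol
Conditions: i-Bu2AlH (5 equiv), CH2Cl2, −78 → 0 °C; aq. potassium sodium tartrate
Reagents that add atoms: none
Why: Excess DIBAL-H reduces both conjugated esters 1,2 to the allylic diol, and any butenolide formed on the way is reduced to the same (Z)-diol.

Step 16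
Reactants: 30 (2Z)-2-{(3E)-4-methyl-6-[(1S)-2,6,6-trimethylcyclohex-2-en-1-yl]hex-3-en-1-yl}but-2-ene-1,4-diol
Product: 31 (2Z)-2-{(3E)-4-methyl-6-[(1S)-2,6,6-trimethylcyclohex-2-en-1-yl]hex-3-en-1-yl}but-2-ene-1,4-diyl diacetate (target)
Conditions: Ac2O (3 equiv), pyridine, DMAP (cat.), CH2Cl2, 0 °C → rt
Reagents that add atoms: acetic anhydride, CC(=O)OC(C)=O
Why: DMAP-catalysed acylation of both primary allylic alcohols under basic conditions, which avoids acid-induced cyclisation of the (Z)-diol and migration of the ring alkene.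

**Compound list**

1 | isobutyraldehyde (2-methylpropanal) | CC(C)C=O | starting material
2 | ethyl vinyl ketone (pent-1-en-3-one) | CCC(=O)C=C | starting material
3 | 2,2-dimethyl-5-oxoheptanal | CCC(=O)CCC(C)(C)C=O | intermediate
4 | 3-hydroxy-2,4,4-trimethylcyclohexan-1-one (racemic diastereomer mixture) | CC1C(=O)CCC(C)(C)C1O | intermediate
5 | 2,4,4-trimethylcyclohex-2-en-1-one | CC1=CC(C)(C)CCC1=O | intermediate
6 | (1R)-2,4,4-trimethylcyclohex-2-en-1-ol | CC1=CC(C)(C)CC[C@H]1O | intermediate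
7 | N,N-dimethylacetamide dimethyl acetal (1,1-dimethoxy-N,N-dimethylethan-1-amine) | COC(C)(OC)N(C)C | starting material
8 | 1-methoxy-N,N-dimethyl-1-{[(1R)-2,4,4-trimethylcyclohex-2-en-1-yl]oxy}ethan-1-amine (mixed N,O-acetal, acetal carbon unassigned) | COC(C)(N(C)C)O[C@H]1C(C)=CC(C)(C)CC1 | intermediate
9 | N,N-dimethyl-1-{[(1R)-2,4,4-trimethylcyclohex-2-en-1-yl]oxy}ethen-1-amine (ketene N,O-acetal) | C=C(N(C)C)O[C@H]1C(C)=CC(C)(C)CC1 | intermediate
10 | N,N-dimethyl-2-[(1S)-2,6,6-trimethylcyclohex-2-en-1-yl]acetamide | CN(C)C(=O)C[C@@H]1C(C)=CCCC1(C)C | intermediate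
11 | 2-[(1S)-2,6,6-trimethylcyclohex-2-en-1-yl]ethan-1-ol | OCC[C@@H]1C(C)=CCCC1(C)C | intermediate
12 | (6S)-6-(2-bromoethyl)-1,5,5-trimethylcyclohex-1-ene | BrCC[C@@H]1C(C)=CCCC1(C)C | intermediate
13 | {2-[(1S)-2,6,6-trimethylcyclohex-2-en-1-yl]ethyl}magnesium bromide | Br[Mg]CC[C@@H]1C(C)=CCCC1(C)C | intermediate
14 | 3-[(1S)-2,6,6-trimethylcyclohex-2-en-1-yl]propanoic acid | OC(=O)CC[C@@H]1C(C)=CCCC1(C)C | intermediate
15 | ethyl acetate | CCOC(C)=O | starting material
16 | 1-{3-[(1S)-2,6,6-trimethylcyclohex-2-en-1-yl]propanoyl}-1H-imidazole | O=C(CC[C@@H]1C(C)=CCCC1(C)C)n1ccnc1 | intermediate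
17 | lithium 1-ethoxyethen-1-olate (lithium enolate of ethyl acetate) | [Li+].C=C([O-])OCC | intermediate
18 | ethyl 3-oxo-5-[(1S)-2,6,6-trimethylcyclohex-2-en-1-yl]pentanoate | CCOC(=O)CC(=O)CC[C@@H]1C(C)=CCCC1(C)C | intermediate
19 | sodium (Z)-enolate of 18 | [Na+].CCOC(=O)/C=C(\[O-])CC[C@@H]1C(C)=CCCC1(C)C | intermediate
20 | ethyl (2Z)-3-[(diethoxyphosphoryl)oxy]-5-[(1S)-2,6,6-trimethylcyclohex-2-en-1-yl]pent-2-enoate | CCOC(=O)/C=C(\OP(=O)(OCC)OCC)CC[C@@H]1C(C)=CCCC1(C)C | intermediate
21 | ethyl (2E)-3-methyl-5-[(1S)-2,6,6-trimethylcyclohex-2-en-1-yl]pent-2-enoate | CCOC(=O)/C=C(\C)CC[C@@H]1C(C)=CCCC1(C)C | intermediate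
22 | (2E)-3-methyl-5-[(1S)-2,6,6-trimethylcyclohex-2-en-1-yl]pent-2-en-1-ol | OC/C=C(\C)CC[C@@H]1C(C)=CCCC1(C)C | intermediate
23 | (6S)-6-[(3E)-5-bromo-3-methylpent-3-en-1-yl]-1,5,5-trimethylcyclohex-1-ene | BrC/C=C(\C)CC[C@@H]1C(C)=CCCC1(C)C | intermediate
24 | methyl acetoacetate | COC(=O)CC(C)=O | starting material
25 | sodium lithium dianion of methyl acetoacetate | [Na+].[Li+].C=C([O-])C=C([O-])OC | intermediate
26 | methyl (6E)-7-methyl-3-oxo-9-[(1S)-2,6,6-trimethylcyclohex-2-en-1-yl]non-6-enoate | COC(=O)CC(=O)CC/C=C(\C)CC[C@@H]1C(C)=CCCC1(C)C | intermediate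
27 | sodium (Z)-enolate of 26 | [Na+].COC(=O)/C=C(\[O-])CC/C=C(\C)CC[C@@H]1C(C)=CCCC1(C)C | intermediate
28 | methyl (2Z,6E)-7-methyl-3-{[(trifluoromethyl)sulfonyl]oxy}-9-[(1S)-2,6,6-trimethylcyclohex-2-en-1-yl]nona-2,6-dienoate | COC(=O)/C=C(\OS(=O)(=O)C(F)(F)F)CC/C=C(\C)CC[C@@H]1C(C)=CCCC1(C)C | intermediate
29 | dimethyl (2Z)-2-{(3E)-4-methyl-6-[(1S)-2,6,6-trimethylcyclohex-2-en-1-yl]hex-3-en-1-yl}but-2-enedioate | COC(=O)/C=C(\C(=O)OC)CC/C=C(\C)CC[C@@H]1C(C)=CCCC1(C)C | intermediate
30 | (2Z)-2-{(3E)-4-methyl-6-[(1S)-2,6,6-trimethylcyclohex-2-en-1-yl]hex-3-en-1-yl}but-2-ene-1,4-diol | OC/C=C(\CO)CC/C=C(\C)CC[C@@H]1C(C)=CCCC1(C)C | intermediate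
31 | (2Z)-2-{(3E)-4-methyl-6-[(1S)-2,6,6-trimethylcyclohex-2-en-1-yl]hex-3-en-1-yl}but-2-ene-1,4-diyl diacetate | CC(=O)OC/C=C(/CC/C=C(\C)CC[C@@H]1C(C)=CCCC1(C)C)COC(C)=O | target

**Step count and risks**

Total step count: 16. Longest linear sequence: 16 steps (1 and 2 to 31; the route is fully linear).

Steps most likely to fail:

Step 2 (enantioselectivity of the CBS reduction on this enone). The fallback sets out from enone 5 and comes back at alcohol 6. Luche reduction (NaBH4, CeCl3·7H2O, MeOH, 0 °C) gives racemic 2,4,4-trimethylcyclohex-2-en-1-ol F1. Kinetic resolution by lipase-catalysed acylation (Burkholderia cepacia lipase, vinyl butanoate, t-BuOMe, rt, stopped near 45–50 % conversion) is expected to acylate the (R)-enantiomer faster (Kazlauskas rule, with the methyl-bearing alkene carbon as the large group). This gives (1R)-2,4,4-trimethylcyclohex-2-en-1-yl butanoate F2, which is separated from the unreacted (S)-alcohol by chromatography. Methanolysis (K2CO3, MeOH, rt) releases 6; the configuration should be confirmed by Mosher ester analysis.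

Step 3 (the [3,3] shift must form a C–C bond next to the quaternary carbon; elimination to a diene can compete at 140 °C). The fallback sets out from alcohol 6 and comes back at alcohol 11, replacing the thermal amide-acetal rearrangement by a low-temperature ester-enolate one. Acetylation (Ac2O, pyridine, DMAP) gives (1R)-2,4,4-trimethylcyclohex-2-en-1-yl acetate F3. Enolisation and silylation (LiN(iPr)2, Me3SiCl, THF, −78 °C) give the trimethylsilyl ketene acetal F4. On warming to 60 °C this undergoes Ireland–Claisen rearrangement with the same suprafacial chirality transfer to trimethylsilyl 2-[(1S)-2,6,6-trimethylcyclohex-2-en-1-yl]acetate F5. Aqueous work-up hydrolyses it to 2-[(1S)-2,6,6-trimethylcyclohex-2-en-1-yl]acetic acid F6, and LiAlH4 (THF, 0 °C) reduces this to 11.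

Step 14 (amine or phosphine may isomerise the maleate to the fumarate or to the exocyclic alkylidene succinate, which would spoil the 2Z geometry). The fallback sets out from triflate 28 and comes back at diol 30. Stille coupling with Bu3SnCH2OH (Pd(PPh3)4, LiCl, dioxane, 90 °C) gives methyl (2Z,6E)-3-(hydroxymethyl)-7-methyl-9-[(1S)-2,6,6-trimethylcyclohex-2-en-1-yl]nona-2,6-dienoate F7. This lactonises (spontaneously, or with pyridinium p-toluenesulfonate) to 4-{(3E)-4-methyl-6-[(1S)-2,6,6-trimethylcyclohex-2-en-1-yl]hex-3-en-1-yl}furan-2(5H)-one F8. Only the Z isomer can close, so the ring locks the geometry. Excess i-Bu2AlH (CH2Cl2, −78 °C → rt) then reduces the butenolide to 30.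

**Further compounds**

F1 | step 2 | racemic 2,4,4-trimethylcyclohex-2-en-1-ol | CC1=CC(C)(C)CCC1O
F2 | step 2 | (1R)-2,4,4-trimethylcyclohex-2-en-1-yl butanoate | CCCC(=O)O[C@H]1C(C)=CC(C)(C)CC1
F3 | step 3 | (1R)-2,4,4-trimethylcyclohex-2-en-1-yl acetate | CC(=O)O[C@H]1C(C)=CC(C)(C)CC1
F4 | step 3 | trimethyl[(1-{[(1R)-2,4,4-trimethylcyclohex-2-en-1-yl]oxy}ethenyl)oxy]silane | C=C(O[Si](C)(C)C)O[C@H]1C(C)=CC(C)(C)CC1
F5 | step 3 | trimethylsilyl 2-[(1S)-2,6,6-trimethylcyclohex-2-en-1-yl]acetate | C[Si](C)(C)OC(=O)C[C@@H]1C(C)=CCCC1(C)C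
F6 | step 3 | 2-[(1S)-2,6,6-trimethylcyclohex-2-en-1-yl]acetic acid | OC(=O)C[C@@H]1C(C)=CCCC1(C)C
F7 | step 14 | methyl (2Z,6E)-3-(hydroxymethyl)-7-methyl-9-[(1S)-2,6,6-trimethylcyclohex-2-en-1-yl]nona-2,6-dienoate | COC(=O)/C=C(\CO)CC/C=C(\C)CC[C@@H]1C(C)=CCCC1(C)C
F8 | step 14 | 4-{(3E)-4-methyl-6-[(1S)-2,6,6-trimethylcyclohex-2-en-1-yl]hex-3-en-1-yl}furan-2(5H)-one | O=C1C=C(CC/C=C(\C)CC[C@@H]2C(C)=CCCC2(C)C)CO1
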